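The runs are simulated from invented constants, noise included.

Ash is read at 5.0 min and birch at 20 min, from the same charges of free monomer and pre-initiator, and the question is whether the later reading finds longer chains.

| flask | free monomer | pre-initiator | remark | time |
|---|---|---|---|---|
| Thursday's | 0.010 M | 140 µM | run made earlier |  |
| Friday's | 0.010 M | 220 µM | run made earlier |  |
| ash | 0.010 M | 100 µM |  | 5.0 min |
| birch | 0.010 M | 100 µM |  | 20 min |

- Thursday's (time / min: monomer in chains / %): 0.500: 1.0; 1.00: 0.9; 1.50: 3.0; 2.50: 9.1; 3.00: 9.1; 4.00: 15.1
- Friday's (time / min: monomer in chains / %): 0.500: 0.4; 1.00: 4.8; 1.50: 6.7; 2.50: 12.6; 3.00: 16.5; 4.00: 20.8

(standard deviation of a reading: 1 percentage point)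

1. which of the two ends with the longer chains by the average number of monomer units in a chain (chains begun, living or dead) ("neither" if they lie within 10%) (ash / birch / neither)
2. average number of monomer units in a chain (chains begun, living or dead) at the end, ash
3. average number of monomer units in a chain (chains begun, living or dead) at the end, birch

- the average divides the monomer in chains by the number of chains begun, living and dead together
- the earlier runs were read with a standard deviation of 1 percentage point
- candidate steps: free monomer + initiator -> living end + monomer in chains; free monomer + living end -> monomer in chains + living end; living end + free monomer -> dead end; pre-initiator -> initiator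
- the earlier runs do not show the number of chains; that part of a forecast is a guess

The readings form a ladder of times. On the lowest rung stands a lag: at 0.500 min, Thursday's run shows 1.0% and Friday's 0.4%, against a scatter of 1 percentage point. On the next rung, at 4.00 min, Thursday's run holds 15.1% and Friday's 20.8%. That makes 10.8 units of monomer in chains per pre-initiator charged in Thursday's run; this is the yield per charge. Friday's run gives 9.45, although its charge is 1.57 times Thursday's, so monomer in chains went with the charge.

One pre-initiator can begin one chain at most, so the yield per charge is a floor under the average length (the number-average degree of polymerisation). The length is this yield divided by the share of the charge that has begun chains, and the runs do not show that share. The top rung, where chains stop being added, lies beyond the readings, since monomer in chains still rises between 3.00 min and 4.00 min, from 9.1% to 15.1% in Thursday's run and from 16.5% to 20.8% in Friday's. The reckoning made here therefore commits to a floor of about 10.8 units for ash and leaves birch open.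

The forecast commits further: birch has the longer chains, with 14 units in ash and 42 in birch, on the ground that “the living ends then hold roughly constant, with little visible death”.

The steps and constants of the flask are these:

    free monomer + initiator → living end + monomer in chains (k = 0.440 /M/s)
    free monomer + living end → monomer in chains + living end, rate k2*[living end]*[free monomer] (k = 140 /M/s)
    living end + free monomer → dead end (k = 8.30 /M/s)
    pre-initiator → initiator (k = 0.0280 /s)

Ash ends at 17.4 units and birch at 17.9, so the answer is neither, and one plus the ratio of the growth constant to the death constant is 17.9. In ash at 5.00 min, the yield per charge is 11.4, below the length, with 3.43 × 10⁻⁵ M of initiator left. In birch at 20.0 min, it is 17.6, with 1.28 × 10⁻⁶ M of initiator left. Ash read at 3.0 min yields 7.53 per charge, where the runs read 6.50 and 7.50 at that time, and with 45.0 µM of chains begun its length is 16.7.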